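## Analysis of the target

Compound 32 is a benzophenone in which ring A is the fully substituted benzene ring of a 2,2-dimethylchroman and ring B is a 3-hydroxyphenyl group. Going round ring A, C5 carries a methoxy group, C6 a ten-carbon 5-methyl-2-(prop-1-en-2-yl)hex-5-enyl chain, C7 a free hydroxyl and C8 the aroyl group, while C8a and C4a carry the pyran oxygen O1 and the C4 methylene. There are two stereocentres: the secondary carbinol C3 (R) next to the gem-dimethyl carbon C2, and the side-chain carbon C2' (R) that bears the isopropenyl group. They lie six bonds apart on opposite sides of ring A, so neither can direct the other and each has to be set on its own in absolute terms. The sensitive groups are the two 1,1-disubstituted alkenes (protonation gives tertiary cations that O7 can capture, and hydrogenation is excluded), the electron-rich trioxygenated ring, the three free hydroxyls and the crowded diaryl ketone. The difficulty is regiochemical: the three ring oxygens must end in three different states (methyl ether, free phenol, cyclic ether), and C6 and C8, each flanked by two oxygens, must receive different carbon substituents. The plan rests on the carbonyl carbon that bridges C8 of ring A and C1' of ring B. It can be delivered as carbon monoxide 17 between an iodide at C8 and a ring B boronic acid, and C8 is the carbon between the two oxygens of a symmetrical resorcinol, where iodine can be placed with certainty before the pyran ring exists.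

## Retrosynthetic reasoning

**Protecting groups.** 32 is taken back to tris-acetal 30; only the three O–CH2 acetal bonds at O3, O7 and O3' are cut. The cut comes last so that no free hydroxyl is present in any palladium-mediated step. The forward reaction has to unmask one secondary alkyl and two aryl acetals without Brønsted acid, because both alkenes are by then in the molecule; the silylated intermediate 31 is hydrolysed in the same flask.

**C6–C1' bond.** 30 is cut between ring carbon C6 and the side-chain methylene C1', giving aryl bromide 19 and boron ate complex 29 (made in the flask from iodide 27 by way of alkyllithium 28). No other cut detaches the complete chain without disturbing C2'; breaking C1'–C2' would mean creating that stereocentre on the crowded arene. The gain is convergence, and the acid- and oxidant-sensitive alkenes enter only two steps from the end. The forward reaction must join a β-branched primary alkyl group to an aryl bromide flanked by two oxygen substituents faster than β-hydride elimination.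

**Side chain.** Iodide 27 is related to acid 25 by replacing iodine with a carboxyl group (forward: radical decarboxylation of thiohydroxamate ester 26). 25 is related to keto acid 24 by exchanging the terminal methylene for oxygen, and 24 to keto aldehyde 23 by oxidation level. 23 leads through diol 22 and epoxide 21 to (R)-limonene 20 by rejoining the two carbonyl carbons as the ring alkene. In this mapping C4 of 20 is C2' of 32, C3 is C1', and C5–C6–C1 with its methyl group is C3'–C4'–C5' with its methyl group. C2 is the carbon that is excised and the terminal methylene is added. The stereocentre is thus bought in enantiopure form and never becomes a reacting centre; the price is the one-carbon excision.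

**C6–Br bond.** 19 comes from ketone 18 by electrophilic bromination. C6 is the only ring A position left, and placing the halogen after the carbonylation means the C8 iodide never has to be told apart from a second halide.

**Ketone (key disconnection).** 18 is cut on both sides of the carbonyl carbon, at C8–C(=O) and at C(=O)–C1', giving aryl iodide 11, carbon monoxide 17 and boronic acid 16. Cutting only one of these bonds would call for Friedel–Crafts acylation, which cannot tell C8 from C6, or for an aryl anion at C8 with a ring B carbonyl electrophile, which is kept as the fallback. The double cut is preferred because the iodine it needs is already at C8 for another reason, both partners are simple, and the conditions leave the acetals alone. The forward reaction must make carbonyl insertion outrun direct aryl–aryl coupling at a carbon with two ortho substituents.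

**Ring B.** 16 is taken back through borate 15 and aryllithium 14 to bromide 13 and to 3-bromophenol 12. The acetal goes on before metalation because it must be on the phenol during the key step.

**C3 stereocentre.** 11 is the acetal of alcohol 10, and 10 is traced to chromene 8 through epoxide 9; the C3–O bond and one C4–H bond are removed. The cis-disubstituted, aryl-conjugated alkene of a 2,2-dimethylchromene is a favourable case for catalytic asymmetric epoxidation. Hydride can only enter at the benzylic C4 because C3 is screened by the quaternary C2, so the C3–O bond made under catalyst control is kept. The forward sequence must reduce 9 as soon as it forms, because a benzylic epoxide on a ring with three donor oxygens ionises easily.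

**Pyran ring.** 8 is the acetal of phenol 7, and 7 is cut at O1–C2 and C4–C4a into iododiol 5 and 3-methylbut-2-enal 6. Because 5 is symmetrical and its C2 is blocked by iodine, both hydroxyls and both free ring positions lead to the same chromene. This fixes the methoxy group at C5, the free hydroxyl at C7 and the iodine at C8. The forward reaction is condensation at the ring carbon, dehydration and oxa-6π electrocyclisation, stopped after one annulation.

**Iodine.** 5 is taken back through bis-acetal 4 and aryllithium 3 to 2 and to 5-methoxyresorcinol 1. The C–I bond is made by directed metalation at the one carbon between the two acetal oxygens. This is more dependable than electrophilic iodination of the free resorcinol, where the position between hydroxyl and methoxy competes and over-iodination is likely.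

## Alternatives that were turned down

**Alternative 1:** Ring A is built rather than bought.
- Disconnection: three ring bonds (C5–C6, C7–C8, C4a–C5) are removed, leading to siloxyalkyne A2, which carries the whole side chain, and cyclobutenone A3.
- Forward key step: on heating, A3 opens to a ketene that adds across the electron-rich triple bond of A2; the new four-membered ring opens again, and 6π closure with tautomerisation gives phenol A1. The chain sits at C6 between a free hydroxyl (the later C5 methoxy) and a silyl ether (the later C7 hydroxyl), with the acetal oxygen at the later C8a.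
- For: the mechanism fixes the position of the chain, and the three ring oxygens emerge in three different protected states. The alkyne carbon bonded to the chain would be the carboxyl carbon of acid 25 after one-carbon ynolate homologation of its ester, so the limonene carbon excised in step 16 would become C6. On this point, and in needing no halogenation or cross-coupling at C6, the alternative is stronger.
- Against: A1 is still far from 32. C8 and C4a are both unsubstituted and each flanked by two oxygens, so the aroyl group and the pyran ring would have to be steered by protecting-group logic. C3 would still need epoxidation and reduction, now with both 1,1-disubstituted alkenes exposed to peracid, hydride and acid over many further steps.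
- Comparison: the chosen route offers ring regiochemistry that follows from the symmetry of 5 and one iodine atom, and alkenes that are present only in the last two steps.

**Alternative 2:** The pyranone ring is closed onto a finished benzophenone.
- Disconnection: the C4–C4a bond; the precursor is silyl enol ether A5, an aryl ether of a tertiary α-oxy ketone.
- Forward key step: constant-current oxidation at a carbon anode in a buffered alcoholic electrolyte would generate a radical cation, C4a would bond to the enol ether terminus, and loss of a second electron, the silyl group and a proton would give chroman-3-one A4.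
- For: the C3 oxygen is carried as a ketone, which is robust where epoxide 9 is not, and enantioselective reduction of a ketone next to a quaternary carbon is dependable. On this point the alternative is stronger, and the chosen route keeps this ketone in reserve as a fallback. The benzophenone would come from classical acylation without pressure equipment.
- Against: the arene that must attack is deactivated by the aroyl group at C8 and the acetate at C7. The trioxygenated ring and the enol ether are both oxidisable, so over-oxidation of A4 and capture of the radical cation by the alcohol compete with ring closure. A5 requires O-alkylation of a hydrogen-bonded phenol ortho to a ketone by a tertiary electrophile, and the two phenols flanking the ketone of a symmetrical precursor would have to be told apart without intrinsic bias. The C6 chain and the C3 reduction would still follow, so the sequence is no shorter.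
- Comparison: the chosen route builds the pyran ring by a condensation that cannot go astray on 5 and leaves the ketone to a late step.

**Alternative 3:** The ketone is made by aryne insertion.
- Disconnection: C7–O and C8–C(=O).
- Forward key step: fluoride would release from silyl triflate A7 an aryne with its triple bond between the later C7 and C8. Carboxylic acid A8 would add across it: the carboxylate oxygen bonds to the carbon remote from the neighbouring methoxy group, and the aryl anion then attacks the carbonyl carbon, breaking the C–O bond of the acid and giving ortho-hydroxy ketone A6.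
- For: the ketone is set between two oxygens without transition metal, pressure or toxic gas, and regiochemistry follows from the inductive effect of the methoxy group. On these points it is as good as or better than the chosen key step. The symmetrical 2,6-dioxygenated benzophenone pattern would also give a single chromene later without a blocking group.
- Against: A6 is a simple benzophenone that Friedel–Crafts or Fries chemistry would also give, so the steps spent on A7 buy little. The oxygen at the later C8a is a methyl ether of the same kind as the one at C5 that must stay; the selective demethylation needed would also remove the benzyl ether, which cannot be cleaved by hydrogenolysis once the alkenes are present. The ketone would have to survive the hydride step and every later organometallic step, and the pyran ring, C3 and the C6 chain all still lie ahead.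
- Comparison: the chosen route introduces the ketone after the hydride step, and one iodine atom both controls chromene formation and serves as the handle for the carbonyl.

Key step: step 10

Remark on the chemistry: epoxide 9 is assumed too prone to ionisation at C4 to survive isolation, so it is made and reduced in one operation; 21 and 22 are used as mixtures of ring diastereomers because both of their ring stereocentres are destroyed in step 13.

## Route

Step 1
Reactants: 1 5-methoxybenzene-1,3-diol (5-methoxyresorcinol)
Product: 2 1-methoxy-3,5-bis(methoxymethoxy)benzene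
Conditions: MOMCl (2.5 equiv), i-Pr2NEt, CH2Cl2, 0 °C → rt
Reagents that add atoms: chloromethyl methyl ether (MOMCl), COCCl
Why: Williamson-type O-alkylation of both phenols; the acetals protect and at the same time are the directing groups for step 2.

Step 2
Reactants: 2 1-methoxy-3,5-bis(methoxymethoxy)benzene
Product: 4 2-iodo-5-methoxy-1,3-bis(methoxymethoxy)benzene, via [4-methoxy-2,6-bis(methoxymethoxy)phenyl]lithium 3 (not isolated)
Conditions: n-BuLi, THF, 0 °C; then I2, −78 °C → rt
Reagents that add atoms: iodine, [I][I]
Why: Directed ortho-metalation: the proton between the two chelating acetal oxygens is removed in preference to those flanked by the methoxy group, and iodinolysis of 3 fixes iodine at that carbon.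

Step 3
Reactants: 4 2-iodo-5-methoxy-1,3-bis(methoxymethoxy)benzene
Product: 5 2-iodo-5-methoxybenzene-1,3-diol
Conditions: conc. HCl (cat.), MeOH, 40 °C
Reagents that add atoms: none
Why: Acid-catalysed acetal exchange with methanol frees both phenols; dilute acid and moderate temperature are chosen so that the electron-rich C–I bond is not lost by ipso-protonation.

Step 4
Reactants: 5 2-iodo-5-methoxybenzene-1,3-diol, 6 3-methylbut-2-enal
Product: 7 8-iodo-5-methoxy-2,2-dimethyl-2H-chromen-7-ol
Conditions: ethylenediammonium diacetate (10 mol %), 6 (1.05 equiv), toluene, 110 °C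
Reagents that add atoms: none
Why: Chromenylation of a resorcinol: Knoevenagel-type condensation of the ring carbon between hydroxyl and methoxy with the enal, dehydration to an ortho-quinone methide and oxa-6π electrocyclisation. Iodine blocks the carbon between the hydroxyls and 5 is symmetrical, so only one chromene can form; about one equivalent of 6 limits a second annulation at C6.

Step 5
Reactants: 7 8-iodo-5-methoxy-2,2-dimethyl-2H-chromen-7-ol
Product: 8 8-iodo-5-methoxy-7-(methoxymethoxy)-2,2-dimethyl-2H-chromene
Conditions: MOMCl, i-Pr2NEt, CH2Cl2, 0 °C → rt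
Reagents that add atoms: chloromethyl methyl ether (MOMCl), COCCl
Why: O-alkylation of the remaining phenol, which would not survive the oxidant of step 6 and must be masked in step 10.

Step 6
Reactants: 8 8-iodo-5-methoxy-7-(methoxymethoxy)-2,2-dimethyl-2H-chromene
Product: 10 (3R)-8-iodo-5-methoxy-7-(methoxymethoxy)-2,2-dimethylchroman-3-ol, via (3R,4R)-3,4-epoxy-8-iodo-5-methoxy-7-(methoxymethoxy)-2,2-dimethylchromane 9 (not isolated)
Conditions: (R,R)-[N,N'-bis(3,5-di-tert-butylsalicylidene)cyclohexane-1,2-diaminato]manganese chloride (5 mol %), NMO, mCPBA, CH2Cl2, −78 °C; cold filtration through basic Al2O3; then LiEt3BH, THF, −78 → 0 °C; H2O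
Reagents that add atoms: 3-chloroperoxybenzoic acid (mCPBA), O=C(OO)c1cccc(Cl)c1
Why: Jacobsen–Katsuki epoxidation of a cis-disubstituted, aryl-conjugated alkene (the 2,2-dimethylchromene substrate class); the (R,R) catalyst delivers oxygen to the face that gives (3R,4R)-9, which is reduced at once because its C4–O bond ionises easily. Hydride attacks by SN2 at the benzylic C4 (C3 is screened by the quaternary C2), so the C3–O bond set by the catalyst is retained as the (3R) carbinol.

Step 7
Reactants: 10 (3R)-8-iodo-5-methoxy-7-(methoxymethoxy)-2,2-dimethylchroman-3-ol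
Product: 11 (3R)-8-iodo-5-methoxy-3,7-bis(methoxymethoxy)-2,2-dimethylchromane
Conditions: MOMCl (excess), i-Pr2NEt, n-Bu4NI (cat.), CH2Cl2, 40 °C
Reagents that add atoms: chloromethyl methyl ether (MOMCl), COCCl
Why: Acetal protection of the hindered secondary alcohol, helped by in situ iodide exchange of the chloride; the hydroxyl must not be free to capture the acylpalladium species in step 10.

Step 8
Reactants: 12 3-bromophenol
Product: 13 1-bromo-3-(methoxymethoxy)benzene
Conditions: MOMCl, i-Pr2NEt, CH2Cl2, 0 °C → rt
Reagents that add atoms: chloromethyl methyl ether (MOMCl), COCCl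
Why: O-alkylation of the phenol with the protecting group needed on ring B during the key step.

Step 9
Reactants: 13 1-bromo-3-(methoxymethoxy)benzene
Product: 16 [3-(methoxymethoxy)phenyl]boronic acid, via [3-(methoxymethoxy)phenyl]lithium 14 (not isolated), via lithium [3-(methoxymethoxy)phenyl]tri(propan-2-yloxy)borate 15 (not isolated)
Conditions: n-BuLi, THF, −78 °C; B(Oi-Pr)3, −78 °C → rt; aq. HCl to pH 6, 0 °C
Reagents that add atoms: triisopropyl borate, CC(C)OB(OC(C)C)OC(C)C; water, O
Why: Bromine–lithium exchange is faster at −78 °C than ortho-lithiation next to the acetal; borylation of 14 and hydrolysis of borate 15 at near-neutral pH give the boronic acid with the acetal intact.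

Step 10
Reactants: 11 (3R)-8-iodo-5-methoxy-3,7-bis(methoxymethoxy)-2,2-dimethylchromane, 16 [3-(methoxymethoxy)phenyl]boronic acid, 17 carbon monoxide
Product: 18 [(3R)-5-methoxy-3,7-bis(methoxymethoxy)-2,2-dimethylchroman-8-yl][3-(methoxymethoxy)phenyl]methanone
Conditions: Pd(OAc)2 (5 mol %), di(1-adamantyl)-n-butylphosphine (10 mol %), K2CO3, 17 (10 bar), 16 (1.5 equiv), toluene, 100 °C
Reagents that add atoms: none
Why: Zerovalent palladium carrying the bulky, electron-rich phosphine inserts into the C8–I bond of 11; the divalent arylpalladium iodide is screened on both sides by the C7 acetal oxygen and the pyran oxygen, so transmetalation is slow and coordination and migratory insertion of 17 to the aroylpalladium species come first. The carbonate-activated boronate of 16 then transfers the ring B aryl group to this less crowded acyl complex, and reductive elimination releases 18 and returns zerovalent palladium, so the C8–C(=O) and C(=O)–C1' bonds are made in one operation. The closest known reaction type is the carbonylative Suzuki–Miyaura synthesis of hindered diaryl ketones from di-ortho-substituted aryl iodides. No ring is closed and no stereocentre is formed; C3 is remote and cannot epimerise under carbonate. The step needs carbonylative coupling to win over direct coupling (ketone, not biaryl) and over hydroxy- or alkoxycarbonylation: the first is secured by the di-ortho substitution at C8 together with the pressure of 17, the second by having every hydroxyl of both partners masked as an acetal and by limiting water. An iodide instead of a bromide allows oxidative addition into the electron-rich ring at a temperature the acetals tolerate.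

Step 11
Reactants: 18 [(3R)-5-methoxy-3,7-bis(methoxymethoxy)-2,2-dimethylchroman-8-yl][3-(methoxymethoxy)phenyl]methanone
Product: 19 [(3R)-6-bromo-5-methoxy-3,7-bis(methoxymethoxy)-2,2-dimethylchroman-8-yl][3-(methoxymethoxy)phenyl]methanone
Conditions: NBS (1.05 equiv), MeCN, 0 °C, dark
Reagents that add atoms: N-bromosuccinimide, O=C1CCC(=O)N1Br
Why: Electrophilic aromatic bromination; C6 is the only unsubstituted position of ring A and is activated by three oxygens (two ortho, one para), whereas ring B has one donor and a deactivating carbonyl.

Step 12
Reactants: 20 (R)-limonene [(4R)-1-methyl-4-(prop-1-en-2-yl)cyclohex-1-ene]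
Product: 21 (4R)-1-methyl-4-(prop-1-en-2-yl)-7-oxabicyclo[4.1.0]heptane (limonene 1,2-oxide, cis/trans mixture)
Conditions: mCPBA (1.0 equiv), CH2Cl2, 0 °C
Reagents that add atoms: 3-chloroperoxybenzoic acid (mCPBA), O=C(OO)c1cccc(Cl)c1
Why: Prilezhaev epoxidation; the trisubstituted ring alkene is more nucleophilic than the 1,1-disubstituted isopropenyl group, and C4 is not touched.

Step 13
Reactants: 21 (4R)-1-methyl-4-(prop-1-en-2-yl)-7-oxabicyclo[4.1.0]heptane
Product: 23 (3R)-6-oxo-3-(prop-1-en-2-yl)heptanal, via (4R)-1-methyl-4-(prop-1-en-2-yl)cyclohexane-1,2-diol 22 (not isolated)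
Conditions: H5IO6, THF/H2O, 0 °C → rt
Reagents that add atoms: water, O
Why: Aqueous periodic acid hydrolyses both epoxide diastereomers to diol 22 and cleaves it in the same flask (Malaprade cleavage); the ring carbons become the methyl ketone and the aldehyde, and the stereocentre is β to the aldehyde and cannot enolise.

Step 14
Reactants: 23 (3R)-6-oxo-3-(prop-1-en-2-yl)heptanal
Product: 24 (3R)-6-oxo-3-(prop-1-en-2-yl)heptanoic acid
Conditions: NaClO2, NaH2PO4, 2-methylbut-2-ene, t-BuOH/H2O, 0 °C → rt
Reagents that add atoms: sodium chlorite, [Na+].[O-]Cl=O
Why: Pinnick oxidation of the aldehyde; the scavenger alkene removes hypochlorous acid before it can add to the isopropenyl group.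

Step 15
Reactants: 24 (3R)-6-oxo-3-(prop-1-en-2-yl)heptanoic acid
Product: 25 (3R)-6-methyl-3-(prop-1-en-2-yl)hept-6-enoic acid
Conditions: Ph3PCH3Br (3 equiv), KOt-Bu (4 equiv), THF, 0 °C → rt; then aq. HCl to pH 3
Reagents that add atoms: methyltriphenylphosphonium bromide, C[P+](c1ccccc1)(c1ccccc1)c1ccccc1.[Br-]
Why: Wittig methylenation of the methyl ketone; the carboxylate formed by the first equivalent of base is inert to the ylide, and the stereocentre is β to the carboxyl and γ to the ketone, so it cannot epimerise.

Step 16
Reactants: 25 (3R)-6-methyl-3-(prop-1-en-2-yl)hept-6-enoic acid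
Product: 27 (3S)-3-(iodomethyl)-2,6-dimethylhepta-1,6-diene, via 2-thioxopyridin-1(2H)-yl (3R)-6-methyl-3-(prop-1-en-2-yl)hept-6-enoate 26 (not isolated)
Conditions: 1-hydroxypyridine-2(1H)-thione, DCC, DMAP (cat.), CH2Cl2, 0 °C → rt, dark; then CHI3, hν (tungsten lamp), rt
Reagents that add atoms: iodoform, IC(I)I
Why: Barton decarboxylative iodination: ester 26 fragments in a radical chain to the primary alkyl radical, which takes iodine from iodoform faster than it can cyclise onto either alkene or undergo a 1,2-vinyl shift. This removes the one limonene carbon that is not needed; the stereocentre is not a radical site and only its descriptor changes (iodomethyl now outranks isopropenyl).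

Step 17
Reactants: 19 [(3R)-6-bromo-5-methoxy-3,7-bis(methoxymethoxy)-2,2-dimethylchroman-8-yl][3-(methoxymethoxy)phenyl]methanone, 27 (3S)-3-(iodomethyl)-2,6-dimethylhepta-1,6-diene
Product: 30 {(3R)-5-methoxy-3,7-bis(methoxymethoxy)-2,2-dimethyl-6-[(2R)-5-methyl-2-(prop-1-en-2-yl)hex-5-en-1-yl]chroman-8-yl}[3-(methoxymethoxy)phenyl]methanone, via [(2S)-5-methyl-2-(prop-1-en-2-yl)hex-5-en-1-yl]lithium 28 (not isolated), via lithium B-alkyl-B-methoxy-9-BBN ate complex 29 (not isolated)
Conditions: 27 (1.5 equiv), t-BuLi (2.1 equiv per 27), Et2O, −78 °C; 9-MeO-9-BBN, THF, −78 °C → rt; then 19, Pd(OAc)2 (5 mol %), SPhos (10 mol %), aq. K3PO4, THF/DMF, 60 °C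
Reagents that add atoms: none
Why: B-alkyl Suzuki–Miyaura coupling: lithium–iodine exchange on 27 and capture of 28 by the borinic ester give ate complex 29, whose primary alkyl group is transferred to the arylpalladium bromide formed from 19. SPhos (2-dicyclohexylphosphino-2',6'-dimethoxybiphenyl) promotes oxidative addition into di-ortho-substituted electron-rich bromides and fast reductive elimination ahead of β-hydride elimination. C2' is one carbon away from the reacting centre and keeps its configuration, and the ketone and acetals are inert to the borate.

Step 18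
Reactants: 30 {(3R)-5-methoxy-3,7-bis(methoxymethoxy)-2,2-dimethyl-6-[(2R)-5-methyl-2-(prop-1-en-2-yl)hex-5-en-1-yl]chroman-8-yl}[3-(methoxymethoxy)phenyl]methanone
Product: 32 {(3R)-3,7-dihydroxy-5-methoxy-2,2-dimethyl-6-[(2R)-5-methyl-2-(prop-1-en-2-yl)hex-5-en-1-yl]chroman-8-yl}(3-hydroxyphenyl)methanone, via bis(trimethylsilyl) ether bipyridinium acetal triflate 31 (not isolated)
Conditions: TMSOTf, 2,2'-bipyridyl, CH2Cl2, 0 °C → rt; then H2O, rt
Reagents that add atoms: none
Why: Silyl triflate/2,2'-bipyridyl cleavage of methoxymethyl ethers: the two aryl acetals become trimethylsilyl ethers and the alkyl acetal a bipyridinium acetal salt (31), all of which water hydrolyses. The bipyridyl keeps the medium buffered, so the 1,1-disubstituted alkenes are not protonated and cannot cyclise onto O7; the methyl ether and the ketone are untouched.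

## Compound list

1 | 5-methoxybenzene-1,3-diol (5-methoxyresorcinol) | COc1cc(O)cc(O)c1 | starting material
2 | 1-methoxy-3,5-bis(methoxymethoxy)benzene | COCOc1cc(OC)cc(OCOC)c1 | intermediate
3 | [4-methoxy-2,6-bis(methoxymethoxy)phenyl]lithium | [Li]c1c(OCOC)cc(OC)cc1OCOC | intermediate
4 | 2-iodo-5-methoxy-1,3-bis(methoxymethoxy)benzene | COCOc1cc(OC)cc(OCOC)c1I | intermediate
5 | 2-iodo-5-methoxybenzene-1,3-diol | COc1cc(O)c(I)c(O)c1 | intermediate
6 | 3-methylbut-2-enal | CC(C)=CC=O | starting material
7 | 8-iodo-5-methoxy-2,2-dimethyl-2H-chromen-7-ol | COc1cc(O)c(I)c2OC(C)(C)C=Cc12 | intermediate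
8 | 8-iodo-5-methoxy-7-(methoxymethoxy)-2,2-dimethyl-2H-chromene | COCOc1cc(OC)c2C=CC(C)(C)Oc2c1I | intermediate
9 | (3R,4R)-3,4-epoxy-8-iodo-5-methoxy-7-(methoxymethoxy)-2,2-dimethylchromane | COc1cc(OCOC)c(I)c2c1[C@H]1O[C@H]1C(C)(C)O2 | intermediate
10 | (3R)-8-iodo-5-methoxy-7-(methoxymethoxy)-2,2-dimethylchroman-3-ol | COc1cc(OCOC)c(I)c2c1C[C@@H](O)C(C)(C)O2 | intermediate
11 | (3R)-8-iodo-5-methoxy-3,7-bis(methoxymethoxy)-2,2-dimethylchromane | COc1cc(OCOC)c(I)c2c1C[C@@H](OCOC)C(C)(C)O2 | intermediate
12 | 3-bromophenol | Oc1cccc(Br)c1 | starting material
13 | 1-bromo-3-(methoxymethoxy)benzene | COCOc1cccc(Br)c1 | intermediate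
14 | [3-(methoxymethoxy)phenyl]lithium | [Li]c1cccc(OCOC)c1 | intermediate
15 | lithium [3-(methoxymethoxy)phenyl]tri(propan-2-yloxy)borate | [Li+].CC(C)O[B-](OC(C)C)(OC(C)C)c1cccc(OCOC)c1 | intermediate
16 | [3-(methoxymethoxy)phenyl]boronic acid | OB(O)c1cccc(OCOC)c1 | intermediate
17 | carbon monoxide | [C-]#[O+] | starting material
18 | [(3R)-5-methoxy-3,7-bis(methoxymethoxy)-2,2-dimethylchroman-8-yl][3-(methoxymethoxy)phenyl]methanone | COc1cc(OCOC)c(C(=O)c3cccc(OCOC)c3)c2c1C[C@@H](OCOC)C(C)(C)O2 | intermediate
19 | [(3R)-6-bromo-5-methoxy-3,7-bis(methoxymethoxy)-2,2-dimethylchroman-8-yl][3-(methoxymethoxy)phenyl]methanone | COc1c(Br)c(OCOC)c(C(=O)c3cccc(OCOC)c3)c2c1C[C@@H](OCOC)C(C)(C)O2 | intermediate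
20 | (R)-limonene, (4R)-1-methyl-4-(prop-1-en-2-yl)cyclohex-1-ene | CC1=CC[C@@H](CC1)C(C)=C | starting material
21 | (4R)-1-methyl-4-(prop-1-en-2-yl)-7-oxabicyclo[4.1.0]heptane (limonene 1,2-oxide, cis/trans mixture at the epoxide carbons) | CC12OC1C[C@@H](CC2)C(C)=C | intermediate
22 | (4R)-1-methyl-4-(prop-1-en-2-yl)cyclohexane-1,2-diol (mixture at C1 and C2) | CC1(O)CC[C@H](CC1O)C(C)=C | intermediate
23 | (3R)-6-oxo-3-(prop-1-en-2-yl)heptanal | CC(=O)CC[C@H](CC=O)C(C)=C | intermediate
24 | (3R)-6-oxo-3-(prop-1-en-2-yl)heptanoic acid | CC(=O)CC[C@H](CC(=O)O)C(C)=C | intermediate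
25 | (3R)-6-methyl-3-(prop-1-en-2-yl)hept-6-enoic acid | C=C(C)CC[C@H](CC(=O)O)C(C)=C | intermediate
26 | 2-thioxopyridin-1(2H)-yl (3R)-6-methyl-3-(prop-1-en-2-yl)hept-6-enoate | C=C(C)CC[C@H](CC(=O)On1ccccc1=S)C(C)=C | intermediate
27 | (3S)-3-(iodomethyl)-2,6-dimethylhepta-1,6-diene | C=C(C)CC[C@H](CI)C(C)=C | intermediate
28 | [(2S)-5-methyl-2-(prop-1-en-2-yl)hex-5-en-1-yl]lithium | C=C(C)CC[C@H](C[Li])C(C)=C | intermediate
29 | lithium 9-methoxy-9-[(2S)-5-methyl-2-(prop-1-en-2-yl)hex-5-en-1-yl]-9-boranuidabicyclo[3.3.1]nonane (lithium B-alkyl-B-methoxy-9-BBN ate complex) | [Li+].C=C(C)CC[C@H](C[B-]1(OC)C2CCCC1CCC2)C(C)=C | intermediate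
30 | {(3R)-5-methoxy-3,7-bis(methoxymethoxy)-2,2-dimethyl-6-[(2R)-5-methyl-2-(prop-1-en-2-yl)hex-5-en-1-yl]chroman-8-yl}[3-(methoxymethoxy)phenyl]methanone | C=C(C)CC[C@H](Cc1c(OCOC)c(C(=O)c2cccc(OCOC)c2)c2c(c1OC)C[C@@H](OCOC)C(C)(C)O2)C(=C)C | intermediate
31 | 1-{[((3R)-5-methoxy-2,2-dimethyl-6-[(2R)-5-methyl-2-(prop-1-en-2-yl)hex-5-en-1-yl]-7-(trimethylsilyloxy)-8-[3-(trimethylsilyloxy)benzoyl]chroman-3-yl)oxy]methyl}-2,2'-bipyridin-1-ium trifluoromethanesulfonate (bis(trimethylsilyl) ether bipyridinium acetal triflate) | C=C(C)CC[C@H](Cc1c(O[Si](C)(C)C)c(C(=O)c2cccc(O[Si](C)(C)C)c2)c2c(c1OC)C[C@@H](OC[n+]1ccccc1-c1ccccn1)C(C)(C)O2)C(=C)C.[O-]S(=O)(=O)C(F)(F)F | intermediate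
32 | {(3R)-3,7-dihydroxy-5-methoxy-2,2-dimethyl-6-[(2R)-5-methyl-2-(prop-1-en-2-yl)hex-5-en-1-yl]chroman-8-yl}(3-hydroxyphenyl)methanone | C=C(C)CC[C@H](Cc1c(O)c(C(=O)c2cccc(O)c2)c2c(c1OC)C[C@@H](O)C(C)(C)O2)C(=C)C | target

## Step count and least certain steps

Total step count: 18. Longest linear sequence: 11 steps (steps 1–7, 10, 11, 17, 18). The two stereocentres are set independently (C3 in step 6, C2' from 20), so any enantiomeric impurity of either fragment would show up as a diastereomer of 32.

**Step 10 (key step).** The acylpalladium intermediate may form too slowly at the crowded C8. Reduction of the C–I bond, direct aryl–aryl coupling, or capture of the acyl group by hydroxide or water could then overtake ketone formation; protodeboronation of 16 at 100 °C would add to this. Fallback: the carbonyl is introduced by polar addition and oxidation. Aryllithium 14, generated as in step 9, is quenched with DMF to give 3-(methoxymethoxy)benzaldehyde F1. Iodide 11 is converted by iodine–magnesium exchange (i-PrMgCl·LiCl, THF, −20 °C) into chloro[(3R)-5-methoxy-3,7-bis(methoxymethoxy)-2,2-dimethylchroman-8-yl]magnesium F2, which is added to F1 to give [(3R)-5-methoxy-3,7-bis(methoxymethoxy)-2,2-dimethylchroman-8-yl][3-(methoxymethoxy)phenyl]methanol F3 as both carbinol epimers. Oxidation with Dess–Martin periodinane removes the new stereocentre and returns to 18.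

**Step 6.** The epoxide may ionise at C4 before hydride arrives. A 1,2-hydride shift would then give the achiral 3-ketone, which the hydride reduces without facial control, or carboxylate may add; both lower yield and enantiomeric purity. The peri methoxy group at C5 may also reduce the facial selectivity of oxygen transfer, and the hydride may attack the C–I bond if the mixture warms. Fallback: C3 is set by ketone reduction. Chromene 8 is hydroborated (BH3·THF; boron adds to C3, away from the aryl group) and oxidised (NaBO3·4H2O) to racemic 8-iodo-5-methoxy-7-(methoxymethoxy)-2,2-dimethylchroman-3-ol F4. Dess–Martin periodinane gives 8-iodo-5-methoxy-7-(methoxymethoxy)-2,2-dimethylchroman-3-one F5. Reduction with BH3·SMe2 and (S)-2-methyl-CBS-oxazaborolidine, with the quaternary C2 acting as the large group, should give the (3R) alcohol and so returns to 10.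

**Step 17.** Oxidative addition into the electron-rich C6–Br bond between two oxygen substituents may be slow. The β-branched alkylpalladium intermediate may then undergo β-hydride elimination, giving reduced arene and diene; if that elimination is reversible it could also scramble C2'. Fallback: Negishi coupling. Iodide 27 is treated with zinc dust and LiCl in THF to give iodo[(2S)-5-methyl-2-(prop-1-en-2-yl)hex-5-en-1-yl]zinc F6, which is coupled with bromide 19 using Pd(OAc)2 and CPhos (2-dicyclohexylphosphino-2',6'-bis(dimethylamino)biphenyl) in THF without base. This returns to 30.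

**Step 16.** The primary radical may rearrange before iodine transfer, by 3-exo closure and reopening (a 1,2-vinyl shift that would move the radical onto the stereocentre) or by cyclisation onto the remote alkene. Thiyl or diiodomethyl radicals may also add to the 1,1-disubstituted alkenes. Fallback: a polar excision of the same carbon. Acid 25 is converted into its dianion (LDA, THF) and oxygenated (O2, then Na2SO3) to (3S)-2-hydroxy-6-methyl-3-(prop-1-en-2-yl)hept-6-enoic acid F7. LiAlH4 gives (3S)-6-methyl-3-(prop-1-en-2-yl)hept-6-ene-1,2-diol F8. NaIO4 cleaves F8 to (2S)-5-methyl-2-(prop-1-en-2-yl)hex-5-enal F9, which is reduced in the same flask with NaBH4, before it can enolise, to (2S)-5-methyl-2-(prop-1-en-2-yl)hex-5-en-1-ol F10. I2, PPh3 and imidazole convert F10 into 27.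

**Step 18.** Cleavage of the hindered secondary acetal at O3 may be incomplete. Acid released during hydrolysis may also protonate an alkene, leading to cyclisation onto O7 or to solvent addition. Fallback: the protecting groups are exchanged before the chain is attached. Bromide 19, which has no alkene, is deprotected with HCl in methanol to [(3R)-6-bromo-3,7-dihydroxy-5-methoxy-2,2-dimethylchroman-8-yl](3-hydroxyphenyl)methanone F11. Silylation (TBSOTf, 2,6-lutidine) gives [(3R)-6-bromo-3,7-bis(tert-butyldimethylsilyloxy)-5-methoxy-2,2-dimethylchroman-8-yl][3-(tert-butyldimethylsilyloxy)phenyl]methanone F12. Coupling with 29 as in step 17 gives {(3R)-3,7-bis(tert-butyldimethylsilyloxy)-5-methoxy-2,2-dimethyl-6-[(2R)-5-methyl-2-(prop-1-en-2-yl)hex-5-en-1-yl]chroman-8-yl}[3-(tert-butyldimethylsilyloxy)phenyl]methanone F13. Desilylation with n-Bu4NF buffered with AcOH in THF returns to 32.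

## Further compounds

F1 | step 10 | 3-(methoxymethoxy)benzaldehyde | COCOc1cccc(C=O)c1
F2 | step 10 | chloro[(3R)-5-methoxy-3,7-bis(methoxymethoxy)-2,2-dimethylchroman-8-yl]magnesium | COc1cc(OCOC)c([Mg]Cl)c2c1C[C@@H](OCOC)C(C)(C)O2
F3 | step 10 | [(3R)-5-methoxy-3,7-bis(methoxymethoxy)-2,2-dimethylchroman-8-yl][3-(methoxymethoxy)phenyl]methanol (both carbinol epimers) | COc1cc(OCOC)c(C(O)c3cccc(OCOC)c3)c2c1C[C@@H](OCOC)C(C)(C)O2
F4 | step 6 | racemic 8-iodo-5-methoxy-7-(methoxymethoxy)-2,2-dimethylchroman-3-ol | COc1cc(OCOC)c(I)c2c1CC(O)C(C)(C)O2
F5 | step 6 | 8-iodo-5-methoxy-7-(methoxymethoxy)-2,2-dimethylchroman-3-one | COc1cc(OCOC)c(I)c2c1CC(=O)C(C)(C)O2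
F6 | step 17 | iodo[(2S)-5-methyl-2-(prop-1-en-2-yl)hex-5-en-1-yl]zinc | C=C(C)CC[C@H](C[Zn]I)C(C)=C
F7 | step 16 | (3S)-2-hydroxy-6-methyl-3-(prop-1-en-2-yl)hept-6-enoic acid (both C2 epimers) | C=C(C)CC[C@H](C(O)C(=O)O)C(C)=C
F8 | step 16 | (3S)-6-methyl-3-(prop-1-en-2-yl)hept-6-ene-1,2-diol (both C2 epimers) | C=C(C)CC[C@H](C(O)CO)C(C)=C
F9 | step 16 | (2S)-5-methyl-2-(prop-1-en-2-yl)hex-5-enal | C=C(C)CC[C@H](C=O)C(C)=C
F10 | step 16 | (2S)-5-methyl-2-(prop-1-en-2-yl)hex-5-en-1-ol | C=C(C)CC[C@H](CO)C(C)=C
F11 | step 18 | [(3R)-6-bromo-3,7-dihydroxy-5-methoxy-2,2-dimethylchroman-8-yl](3-hydroxyphenyl)methanone | COc1c(Br)c(O)c(C(=O)c3cccc(O)c3)c2c1C[C@@H](O)C(C)(C)O2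
F12 | step 18 | [(3R)-6-bromo-3,7-bis(tert-butyldimethylsilyloxy)-5-methoxy-2,2-dimethylchroman-8-yl][3-(tert-butyldimethylsilyloxy)phenyl]methanone | COc1c(Br)c(O[Si](C)(C)C(C)(C)C)c(C(=O)c3cccc(O[Si](C)(C)C(C)(C)C)c3)c2c1C[C@@H](O[Si](C)(C)C(C)(C)C)C(C)(C)O2
F13 | step 18 | {(3R)-3,7-bis(tert-butyldimethylsilyloxy)-5-methoxy-2,2-dimethyl-6-[(2R)-5-methyl-2-(prop-1-en-2-yl)hex-5-en-1-yl]chroman-8-yl}[3-(tert-butyldimethylsilyloxy)phenyl]methanone | C=C(C)CC[C@H](Cc1c(O[Si](C)(C)C(C)(C)C)c(C(=O)c2cccc(O[Si](C)(C)C(C)(C)C)c2)c2c(c1OC)C[C@@H](O[Si](C)(C)C(C)(C)C)C(C)(C)O2)C(=C)C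
A1 | alternative 1 | 5-(methoxymethoxy)-2-[(2R)-5-methyl-2-(prop-1-en-2-yl)hex-5-en-1-yl]-3-(triisopropylsilyloxy)phenol | C=C(C)CC[C@H](Cc1c(O)cc(OCOC)cc1O[Si](C(C)C)(C(C)C)C(C)C)C(=C)C
A2 | alternative 1 | triisopropyl{[(4R)-7-methyl-4-(prop-1-en-2-yl)oct-7-en-1-yn-1-yl]oxy}silane | C=C(C)CC[C@H](CC#CO[Si](C(C)C)(C(C)C)C(C)C)C(C)=C
A3 | alternative 1 | 3-(methoxymethoxy)cyclobut-2-en-1-one | COCOC1=CC(=O)C1
A4 | alternative 2 | 5-methoxy-2,2-dimethyl-3-oxo-8-[3-(triisopropylsilyloxy)benzoyl]chroman-7-yl acetate | CC(=O)Oc1cc(OC)c2c(c1C(=O)c1cccc(O[Si](C(C)C)(C(C)C)C(C)C)c1)OC(C)(C)C(=O)C2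
A5 | alternative 2 | 3-({3-[(tert-butyldimethylsilyl)oxy]-2-methylbut-3-en-2-yl}oxy)-5-methoxy-2-[3-(triisopropylsilyloxy)benzoyl]phenyl acetate | CC(=O)Oc1cc(OC)cc(OC(C)(C)C(=C)O[Si](C)(C)C(C)(C)C)c1C(=O)c1cccc(O[Si](C(C)C)(C(C)C)C(C)C)c1
A6 | alternative 3 | [3-(benzyloxy)phenyl](2-hydroxy-4,6-dimethoxyphenyl)methanone | COc1cc(OC)c(C(=O)c2cccc(OCc3ccccc3)c2)c(O)c1
A7 | alternative 3 | 3,5-dimethoxy-2-(trimethylsilyl)phenyl trifluoromethanesulfonate | COc1cc(OC)c([Si](C)(C)C)c(OS(=O)(=O)C(F)(F)F)c1
A8 | alternative 3 | 3-(benzyloxy)benzoic acid | OC(=O)c1cccc(OCc2ccccc2)c1
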